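**Retrosynthetic overview**
1. Ring C is closed last. The O1–C2 bond is formed by a chalcone-isomerase-type, catalyst-controlled 6-endo-trig oxa-Michael addition of the free 2'-hydroxychalcone, with no activating ester, so C2 (S) is set in the ring-forming event itself.
2. The chalcone is cut at the aryl–C(=O) bond, not at Cα–Cβ. The intact C6–C3 4-methoxycinnamoyl unit is passed O→C onto ring A (ester, then Fries), the laboratory counterpart of the chalcone-synthase Claisen C-acylation that starts from p-coumaroyl-CoA.
3. The A-ring partner, 2,3,4,5-tetramethoxyphenol, comes from 3,4,5-trimethoxyphenol by bromination and Cu-catalysed methoxylation. This is done early so that no base ever meets the stereocentre.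
4. Rings A and B are bought as arenes. The order is A-ring oxygenation, then C-cinnamoylation, then ring C.

Assumption: the route is written for the thiourea pseudoenantiomer that gives the 2S series (checked on the first run by CD: negative Cotton effect near 285 nm, positive near 330 nm); the quinidine- and quinine-derived catalysts are equally available.

**Route**

Step 1
Reactants: 1 3,4,5-trimethoxyphenol
Product: 2 2-bromo-3,4,5-trimethoxyphenol
Conditions: NBS (1.0 equiv), CH2Cl2, −40 → 0 °C, dark, 2 h
Reagents that add atoms: N-bromosuccinimide, O=C1CCC(=O)N1Br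
Why: Electrophilic aromatic bromination; the two free ring positions of 1 are equivalent (ortho to OH, para to an OMe) and the para position is blocked, so one equivalent of NBS at low temperature gives a single monobromide, and no stereocentre is involved.

Step 2
Reactants: 2 2-bromo-3,4,5-trimethoxyphenol
Product: 3 2,3,4,5-tetramethoxyphenol
Conditions: NaOMe (25 % in MeOH, 6 equiv), CuBr (15 mol %), DMF, 110 °C, N2, 8 h; then 1 M HCl under N2
Reagents that add atoms: sodium methoxide, C[O-].[Na+]
Why: Ullmann-type Cu(I)-catalysed methoxylation of an aryl bromide ortho to a free phenoxide, the same reaction type that converts 5-bromovanillin into syringaldehyde; the methyl ethers are inert and exclusion of air protects the electron-rich phenoxide.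

Step 3
Reactants: 3 2,3,4,5-tetramethoxyphenol; 4 (E)-4-methoxycinnamic acid
Product: 8 (E)-2'-hydroxy-3',4',5',6',4-pentamethoxychalcone, via 4-methoxycinnamoyl chloride 5 (not isolated), via aryl 4-methoxycinnamate 6 (not isolated), via chalcone BF2 chelate 7 (not isolated)
Conditions: 4, SOCl2 (1.5 equiv), cat. DMF, toluene, 70 °C, evaporate; add 3, BF3·OEt2 (neat), 90 °C, 30 min; H2O–MeOH, 50 °C
Reagents that add atoms: none
Why: Acid chloride formation and O-acylation are followed by a BF3-promoted Fries rearrangement (a Claisen-type C-acylation that transfers the whole cinnamoyl unit), which can only end at the single free ring carbon ortho to the oxygen, as known for 3,4,5-trimethoxyphenol with cinnamoyl chlorides; capture as the BF2 chelate ties up the phenol oxygen and so blocks racemic acid-catalysed ring closure, and the E-alkene is retained.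

Step 4
Reactants: 8 (E)-2'-hydroxy-3',4',5',6',4-pentamethoxychalcone
Product: 9 (2S)-5,6,7,8,4'-pentamethoxyflavanone
Conditions: 1-[3,5-bis(trifluoromethyl)phenyl]-3-(6'-methoxycinchonan-9-yl)thiourea (10 mol %, 9-epi-quinidine or 9-epi-quinine form as required for 2S), toluene (0.1 M), 20 °C, 72–96 h, stop at about 90 % conversion; SiO2 plug; recrystallise (EtOH)
Reagents that add atoms: none
Why: Organocatalytic enantioselective intramolecular oxa-Michael addition (chalcone-isomerase mimic), in which the quinuclidine nitrogen deprotonates the 2'-OH while the thiourea hydrogen-bonds the enone carbonyl, so the phenoxide adds to the Si face of C-β and sets C2 as S under kinetic control; the 6'-OMe twists the aryl ketone and favours the flavanone, so retro-Michael racemisation by the weak amine base stays slow.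

**Compound list**
1 | 3,4,5-trimethoxyphenol | COc1cc(O)cc(OC)c1OC | starting material
2 | 2-bromo-3,4,5-trimethoxyphenol | COc1cc(O)c(Br)c(OC)c1OC | intermediate
3 | 2,3,4,5-tetramethoxyphenol | COc1cc(O)c(OC)c(OC)c1OC | intermediate
4 | (E)-4-methoxycinnamic acid | COc1ccc(/C=C/C(=O)O)cc1 | starting material
5 | (E)-4-methoxycinnamoyl chloride | COc1ccc(/C=C/C(=O)Cl)cc1 | intermediate
6 | 2,3,4,5-tetramethoxyphenyl (E)-3-(4-methoxyphenyl)prop-2-enoate | COc1ccc(/C=C/C(=O)Oc2cc(OC)c(OC)c(OC)c2OC)cc1 | intermediate
7 | BF2 chelate of 8 (six-membered O–BF2–O ring through the 2'-oxygen and the carbonyl oxygen, E-styryl group on the former carbonyl carbon) | COc1ccc(/C=C/C2=[O+][B-](F)(F)Oc3c(OC)c(OC)c(OC)c(OC)c32)cc1 | intermediate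
8 | (E)-1-(2-hydroxy-3,4,5,6-tetramethoxyphenyl)-3-(4-methoxyphenyl)prop-2-en-1-one (2'-hydroxy-3',4',5',6',4-pentamethoxychalcone) | COc1ccc(/C=C/C(=O)c2c(O)c(OC)c(OC)c(OC)c2OC)cc1 | intermediate
9 | (2S)-5,6,7,8-tetramethoxy-2-(4-methoxyphenyl)chroman-4-one ((2S)-5,6,7,8,4'-pentamethoxyflavanone) | COc1ccc([C@@H]2CC(=O)c3c(OC)c(OC)c(OC)c(OC)c3O2)cc1 | target

**Totals and risks**
Total step count: 4. Longest linear sequence: 4 steps (1 → 2 → 3 → 8 → 9). Compound 4 enters at step 3 without any steps of its own.

**Step 4** is the riskiest.
- The enone carries no activating group and its β-aryl ring is electron-rich, so closure may be slow.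
- Conversion may stall at the chalcone/flavanone equilibrium.
- Long contact with the amine can erode the ee.
- The sense of induction has to be confirmed.

The fallback sets out from 8 and comes back at 9.
- Compound 8 is closed without stereocontrol (NaOAc, EtOH, reflux) to racemic 5,6,7,8,4'-pentamethoxyflavanone F1.
- This is resolved kinetically by Noyori-type asymmetric transfer hydrogenation ([Cp*RhCl((R,R)-TsDPEN)] 1 mol %, HCO2H/Et3N, EtOAc, rt, stopped near 52 % conversion).
- The (R,R) catalyst makes 4R carbinols from aryl ketones of this type, so it consumes the 2R ketone as (2R,4R)-cis-5,6,7,8,4'-pentamethoxyflavan-4-ol F2.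
- Compound 9 is left untouched and is separated by chromatography.

**Step 3** is second.
- The stabilised 4-methoxycinnamoyl system can instead undergo conjugate Friedel–Crafts hydroarylation to a 4-aryl-3,4-dihydrocoumarin.
- Hot BF3 may also cleave the 6'-OMe.

The fallback sets out from 3 and comes back at 8.
- Compound 3 is C-acetylated (AcOH, BF3·OEt2, 80 °C) to 1-(2-hydroxy-3,4,5,6-tetramethoxyphenyl)ethan-1-one F3.
- This is condensed with 4-methoxybenzaldehyde in a Claisen–Schmidt aldol condensation (KOH, EtOH, rt, cold acidification) to give 8.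

**Step 2** is third.
- The very electron-rich ortho-bromophenoxide may protodebrominate back to 1 or oxidise before C–O coupling.

The fallback avoids copper entirely. It sets out from 1, bypasses 2 and 3, and comes back at 8.
- Compound 1 is oxidised at the ortho position with IBX (DMF, rt) to 3,4,5-trimethoxycyclohexa-3,5-diene-1,2-dione F4.
- This is reduced in the same flask with aqueous Na2S2O4 to 3,4,5-trimethoxybenzene-1,2-diol F5.
- The diol is C-cinnamoylated at its only free ring carbon with 5 in BF3·OEt2 to give (E)-1-(2,3-dihydroxy-4,5,6-trimethoxyphenyl)-3-(4-methoxyphenyl)prop-2-en-1-one F6.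
- The non-chelated 3'-OH alone is then methylated (Me2SO4 1.0 equiv, K2CO3, acetone, reflux), while the carbonyl-chelated 2'-OH stays free, giving 8.

**Further compounds**
F1 | step 4 | racemic 5,6,7,8,4'-pentamethoxyflavanone | COc1ccc(C2CC(=O)c3c(OC)c(OC)c(OC)c(OC)c3O2)cc1
F2 | step 4 | (2R,4R)-cis-5,6,7,8,4'-pentamethoxyflavan-4-ol | COc1ccc([C@H]2C[C@@H](O)c3c(OC)c(OC)c(OC)c(OC)c3O2)cc1
F3 | step 3 | 1-(2-hydroxy-3,4,5,6-tetramethoxyphenyl)ethan-1-one | CC(=O)c1c(O)c(OC)c(OC)c(OC)c1OC
F4 | step 2 | 3,4,5-trimethoxycyclohexa-3,5-diene-1,2-dione | COC1=CC(=O)C(=O)C(OC)=C1OC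
F5 | step 2 | 3,4,5-trimethoxybenzene-1,2-diol | COc1cc(O)c(O)c(OC)c1OC
F6 | step 2 | (E)-1-(2,3-dihydroxy-4,5,6-trimethoxyphenyl)-3-(4-methoxyphenyl)prop-2-en-1-one | COc1ccc(/C=C/C(=O)c2c(O)c(O)c(OC)c(OC)c2OC)cc1
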